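# Proposal: CNP0356520.2 by glycol cleavage of a carvone-derived bis-cyclohexene diol

## The problem

Germacrane numbering is used throughout: ring C1–C10, lactone carbons C11–C13, C14 on C10, C15 on C4. The α face is the face of H6 and H7; the β face carries O6 and C11.

The target 26 is a ten-membered carbocycle with a cis-fused α-methylene-γ-butyrolactone at C6–C7 (H6 and H7 syn). It has a ring-cis C4=C5 olefin, a 1,10-epoxide whose parent olefin is also ring-cis, a free C3 carbinol, a C14 primary alcohol and an (R)-2-methylbutanoate on O8. Of its seven stereocentres, C7 can come from the chiral pool and fixes C6 through the lactone ring. C8 is next to C7, but 1,2-induction in a flexible ten-membered ketone is unreliable. C3 and the epoxide carbons are remote and need reagent control, which an allylic ketone at C3 and the C14 allylic alcohol make possible.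

The fragile groups are these. The methylene lactone is a Michael acceptor, open to conjugate reduction and to base-induced olefin migration through C7–H. The 2,3-epoxy alcohol is labile. Any ketone at C3 or C8 is β,γ to the C1=C10 olefin or epoxide. A free O8 cis to C11 can translactonise. The α-centre of the ester can epimerise.

The enabling feature is that C3 and C8 both carry oxygen and face each other across the ring. A bond between them divides the ring into two six-membered rings, C3–C4=C5–C6–C7–C8 and C3–C2–C1=C10–C9–C8, each holding one olefin in exactly the ring-cis geometry required. Read backwards, the ten-membered ring is the product of a glycol cleavage.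

## Retrosynthesis

**26 ⇒ 25.** The two C–O bonds of the oxirane are cut first. The epoxy alcohol is the most fragile group, and an epoxide β,γ to a C3 or C8 ketone would eliminate, so it must come after both reductions. Diol 25 has one ring and two stereocentres fewer. The forward step must be reagent-controlled and must choose the C14 allylic alcohol over the C3 allylic alcohol. A titanium–tartrate epoxidation of the primary, 2,3-(E)-substituted allylic alcohol meets both demands.

**25 ⇒ 24 ⇒ 23 ⇒ 21 ⇒ 20.** These are functional-group changes: the O14–Si bond, the C3–H bond (enone 23), the O8–acyl bond (with acid 22) and the C8–H bond. The order is set by lability. The C8 ketone sits beside the acidic C7–H and β to the lactone oxygen, so it is reduced first. O8 is acylated before C3 is reduced, so two free secondary alcohols never coexist. Dione 20 has only the C6 and C7 stereocentres. The forward steps need a reductant that takes a saturated ketone before an enone, acceptable facial selectivity at C8, and a catalyst-controlled enone reduction at C3.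

**20 ⇒ 19 (key).** The C3–C8 bond is reconnected, turning the 1,6-dione into the ring-fusion diol 19. The neighbouring cuts, C4=C5 or C1=C10 by metathesis or C2–C3 by cycloaddition, must close a ten-membered ring against entropy and transannular strain and leave olefin geometry to chance. In 19 there are only six-membered rings and both olefins are locked cis. The forward reaction is a glycol cleavage that must spare three olefins and works best on the cis diol.

**19 ⇒ 18.** The C1=C10 bond is cut by ring-closing metathesis. Diene 18 has only ring A. A monosubstituted and a 1,1-disubstituted olefin closing a cyclohexene is an easy case.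

**18 ⇒ 13 + 16, and 13 ⇒ 12 ⇒ 11 ⇒ 8 + 9.** The C8–C9 and C2–C3 bonds are cut as two carbonyl allylations. A free C3/C8 1,2-dione on ring A was considered and rejected: two enolisations (toward C7, then C6–H) turn it into a catechol and destroy C7. The ketones are therefore unveiled one at a time. Allyl bromide 9 adds to the C3 ketone of α′-silyloxy enone 8. The C8 carbinol of 11 is then oxidised (12), the tertiary hydroxyl is silylated (13), and the zinc reagent from bromide 16 adds to C8. Both additions must occur on the α face so that the two hydroxyls end up cis.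

**8 ⇒ 6 ⇒ 4 ⇒ 3 ⇒ 2 ⇒ 1.** The C8–O bond comes from a Rubottom oxidation of lactone enone 6. The O6–C6 bond comes from γ-bromination of keto acid 4 (bromide 5) and displacement by the carboxylate, which sets C6 from C7. Acid 4 is (S)-carvone 1 with its isopropenyl methyl raised to the acid level through chloride 2 and enal 3. Carvone supplies C3–C8, C15, C11–C13 and the C7 configuration.

**16 ⇒ 15 ⇒ 14.** The C4 unit is made from 2-methylidenepropane-1,3-diol 14 by monosilylation and bromination. The diol is preferred to 3-chloro-2-(chloromethyl)prop-1-ene because the oxygen must be protected before the organozinc is formed.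

## Roads not taken

**Alternative 1:** The cut is the C4=C5 double bond. A diene whose O3 and O6 are tied by a diisopropylsilylene bridge would be treated with the second-generation Grubbs catalyst (H2IMes)(PCy3)Cl2Ru=CHPh. Metathesis between the C3 isopropenyl and C6 vinyl groups would close the seven-membered silacycle and the carbocycle together, giving A1.
- Merits: the silacycle enforces the ring-cis olefin. Every stereocentre, including C3, C8 and the epoxide, is set before the ring exists. In this respect it is better than the chosen plan, which sets C3 and C8 on a ten-membered ketone.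
- Weak points: forming a trisubstituted olefin while closing a ten-membered ring is among the least favourable metatheses, with oligomerisation and the acrylate as competitors. The substrate is a linear C1–C10 chain with six stereocentres and an epoxide, and it still needs desilylation and lactonisation afterwards.
- Comparison: the chosen plan answers the stereochemical advantage with a ring-forming event that has no entropic or strain barrier, with ring A, C15, C11–C13 and C7 taken from carvone in four steps, and with reagent control or inversion for the carbinols.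

**Alternative 2:** The cut is C2–C3 together with O–C1. A nitrile oxide generated from a C3 oxime with NaOCl would add across the C1=C2 vinyl group and give the isoxazoline-bridged carbocycle A2.
- Merits: one operation forms a C–C bond, the ring, the C1 oxygen and a masked C3 carbonyl, without metals. It installs the C1 oxygen more directly than the chosen plan.
- Weak points: closing a ten-membered ring this way competes with furoxan dimerisation and needs high dilution. C1 is set by substrate control. Afterwards come N–O cleavage under reducing conditions, base-mediated relocation of the 10,14-epoxide to the 1,10-position (an equilibrium), and reduction of the C3 ketone in the ring, with the same uncertainty as here. A2 lacks C13, so the lactone must be methylenated late by enolate chemistry beside an epoxide.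
- Comparison: the chosen plan sets against it a reagent-controlled epoxidation of the C14 allylic alcohol and a methylene lactone carried from step 4, so no late enolate chemistry is needed.

**Alternative 3:** The cut is the C5–C10 bond of a decalin. The tosylhydrazone of the C4 ketone of a 5,10-epoxy decalin would fragment (Eschenmoser–Tanabe) to the C4≡C5 alkyne and the C10 ketone, giving cyclodecynone A3.
- Merits: the ring-forming event is as good as the chosen one; it is the same idea of unveiling the ring by scission of a shared bond, and it is irreversible. C3, C6, C7 and C8 are set on a rigid decalin, which is more predictable than the chosen plan.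
- Weak points: A3 has neither olefin. The alkyne must become a (Z)-trisubstituted olefin with methyl delivered to C4 between two oxygenated carbons. The C10 ketone must become the C1=C10 olefin carrying C14, with C1/C9 regiochemistry to control. The lactone must be closed and methylenated from a CH2CO2Me group. All of this happens on the medium ring.
- Comparison: the chosen plan sets against the better carbinol control the fact that both olefins leave the cleavage with the right position, substituents and geometry, so only two reductions and one epoxidation remain.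

Key step: step 13

Assumption: the target is taken exactly as drawn, with a cis-fused 6,12-lactone (H6 and H7 syn), O8 cis to C11, and the (R)-configured 2-methylbutanoate.

## Route

Step 1
Reactants: 1 (S)-carvone
Product: 2 (5S)-5-(3-chloroprop-1-en-2-yl)-2-methylcyclohex-2-en-1-one
Conditions: Ca(OCl)2, solid CO2, CH2Cl2/H2O, 0 °C
Reagents that add atoms: calcium hypochlorite, [Ca+2].[O-]Cl.[O-]Cl
Why: Ene-type allylic chlorination by HOCl (from Ca(OCl)2 and CO2) attacks only the electron-rich 1,1-disubstituted olefin and shifts it to give the 2-substituted allyl chloride; the enone is inert and C7 is untouched.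

Step 2
Reactants: 2 (5S)-5-(3-chloroprop-1-en-2-yl)-2-methylcyclohex-2-en-1-one
Product: 3 2-[(1S)-4-methyl-5-oxocyclohex-3-en-1-yl]prop-2-enal
Conditions: 4-methylmorpholine N-oxide, NaI (cat.), MeCN, 25 to 50 °C
Reagents that add atoms: 4-methylmorpholine N-oxide, C[N+]1([O-])CCOCC1
Why: Ganem (Kornblum-type) oxidation: the N-oxide displaces the allylic halide under iodide catalysis and the alkoxyammonium salt collapses to the enal and N-methylmorpholine under near-neutral conditions that leave the allylic C7–H in place.

Step 3
Reactants: 3 2-[(1S)-4-methyl-5-oxocyclohex-3-en-1-yl]prop-2-enal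
Product: 4 2-[(1S)-4-methyl-5-oxocyclohex-3-en-1-yl]prop-2-enoic acid
Conditions: NaClO2, NaH2PO4, 2-methylbut-2-ene, t-BuOH/H2O, 0 °C
Reagents that add atoms: sodium chlorite, [Na+].[O-]Cl=O
Why: Pinnick oxidation takes the enal to the acrylic acid without touching the enone or the 1,1-disubstituted olefin; 2-methylbut-2-ene removes the HOCl formed.

Step 4
Reactants: 4 2-[(1S)-4-methyl-5-oxocyclohex-3-en-1-yl]prop-2-enoic acid
Product: 6 (3aS,7aS)-6-methyl-3-methylidene-3,3a,4,7a-tetrahydro-1-benzofuran-2,5-dione (cis-fused lactone enone), via trans-6-bromo acid 5 (not isolated)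
Conditions: N-bromosuccinimide, 2,2′-azobis(2-methylpropionitrile) (cat.), PhCF3, 80 °C; then NaHCO3, DMF, 25 °C
Reagents that add atoms: N-bromosuccinimide, O=C1CCC(=O)N1Br (supplies the bromine of 5; no reagent atom remains in 6)
Why: Wohl–Ziegler bromination removes a C6 hydrogen, whose radical is delocalised over C4–C6 and the C3 carbonyl, and bromine enters anti to the C7 side chain; the carboxylate then displaces bromide by 5-exo-tet SN2 with inversion, so C7 sets C6 (O6 cis to C11), as in the bromination–lactonisation of 3-oxo-4-en-12-oic acids of the eudesmane series. E2 loss of HBr toward C7 is disfavoured because H7 is syn to the bromide.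

Step 5
Reactants: 6 (3aS,7aS)-6-methyl-3-methylidene-3,3a,4,7a-tetrahydro-1-benzofuran-2,5-dione
Product: 8 (3aS,4R,7aS)-6-methyl-3-methylidene-4-[(triethylsilyl)oxy]-3,3a,4,7a-tetrahydro-1-benzofuran-2,5-dione (8α-OSiEt3), via triethylsilyl dienol ether 7 (not isolated)
Conditions: Et3SiOTf, Et3N, CH2Cl2, 0 °C; then mCPBA, NaHCO3, CH2Cl2, −20 °C
Reagents that add atoms: triethylsilyl trifluoromethanesulfonate, CC[Si](CC)(CC)OS(=O)(=O)C(F)(F)F; 3-chloroperoxybenzoic acid, OOC(=O)c1cccc(Cl)c1
Why: Soft enolisation removes a C8 hydrogen and gives the cross-conjugated 2-silyloxy diene; Rubottom oxidation (epoxidation of the enol ether anti to the C7–C11 bond, then silyl migration) puts the C8 silyl ether on the α face and leaves the electron-poor olefins alone.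

Step 6
Reactants: 8 8α-triethylsilyloxy lactone enone; 9 allyl bromide
Product: 11 (3aR,7aS)-5α-allyl-4α,5β-dihydroxy-6-methyl-3-methylidene-3a,4,5,7a-tetrahydro-1-benzofuran-2(3H)-one (3α-allyl-3β,8α-diol), via C8 triethylsilyl ether adduct 10 (not isolated)
Conditions: 9, Zn dust, THF, 0 °C; then 8, −78 °C; aq. NH4Cl; then Bu4NF, AcOH, THF, 0 °C
Reagents that add atoms: none
Why: Allylzinc adds 1,2 to the enone through a six-membered transition state far faster than to the lactone at −78 °C. Axial attack on the half-chair from the α face, anti to the C7 substituent as in additions to carvone, puts the allyl group opposite the lactone; the equatorial, non-chelating OSiEt3 offers no counter-bias. Buffered fluoride then frees the C8 hydroxyl without ionising the tertiary allylic alcohol.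

Step 7
Reactants: 11 3α-allyl-3β,8α-diol
Product: 12 (3aS,7aS)-5α-allyl-5β-hydroxy-6-methyl-3-methylidene-3,3a,5,7a-tetrahydro-1-benzofuran-2,4-dione (C8 ketone, tertiary C3 carbinol)
Conditions: Dess–Martin periodinane, NaHCO3, CH2Cl2, 0 to 25 °C
Reagents that add atoms: none
Why: Dess–Martin oxidation converts the secondary C8 carbinol to the ketone and cannot oxidise the tertiary C3 hydroxyl; buffered neutral conditions avoid α-ketol shift and E1cB opening of the lactone.

Step 8
Reactants: 12 3α-allyl-3β-hydroxy 8-ketone
Product: 13 3β-trimethylsilyl ether of 12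
Conditions: N-(trimethylsilyl)imidazole, CH2Cl2, 25 °C
Reagents that add atoms: N-(trimethylsilyl)imidazole, C[Si](C)(C)n1ccnc1
Why: The reagent silylates the hindered tertiary α-ketol hydroxyl without enolising the C8 ketone; removing the chelating hydroxyl lets the next addition follow the Felkin–Anh mode.

Step 9
Reactants: 14 2-methylidenepropane-1,3-diol
Product: 15 2-({[tert-butyl(dimethyl)silyl]oxy}methyl)prop-2-en-1-ol
Conditions: NaH (1 equiv), THF, 0 °C; then t-BuMe2SiCl, 25 °C
Reagents that add atoms: tert-butyl(chloro)dimethylsilane, CC(C)(C)[Si](C)(C)Cl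
Why: Monosilylation of a symmetric diol through its sparingly soluble monosodium alkoxide, a standard way to the mono-ether.

Step 10
Reactants: 15 2-({[tert-butyl(dimethyl)silyl]oxy}methyl)prop-2-en-1-ol
Product: 16 {[2-(bromomethyl)prop-2-en-1-yl]oxy}(tert-butyl)dimethylsilane
Conditions: CBr4, PPh3, CH2Cl2, 0 °C
Reagents that add atoms: tetrabromomethane, BrC(Br)(Br)Br
Why: Appel bromination of the primary allylic alcohol under neutral conditions; direct and allylic displacement give the same bromide.

Step 11
Reactants: 13 3β-trimethylsilyloxy 8-ketone; 16 silyloxymethyl allyl bromide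
Product: 18 3α-allyl-8α-[2-({[tert-butyl(dimethyl)silyl]oxy}methyl)prop-2-en-1-yl]-3β,8β-diol (cis diol on ring A, lactone intact), via C3 trimethylsilyl ether adduct 17 (not isolated)
Conditions: 16, Zn dust, LiCl, THF, 25 °C; then 13, −78 to −20 °C; then 10% aq. citric acid, MeOH, 0 °C
Reagents that add atoms: none
Why: The 2-substituted allylzinc bromide adds to the hindered ketone through a cyclic six-membered transition state. Attack anti to the perpendicular C3–OSiMe3 bond (Felkin–Anh) coincides with the α face of the cis-fused bicycle, so the new chain enters cis to the C3 allyl group and the two oxygens become cis. Mild acid removes only the trimethylsilyl group.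

Step 12
Reactants: 18 ring-A cis diol with two allyl-type chains
Product: 19 cis-fused hexahydronaphthalene ring-fusion 3β,8β-diol (ring B: C3–C2–C1=C10(CH2OSiMe2t-Bu)–C9–C8; lactone on ring A)
Conditions: second-generation Grubbs catalyst (H2IMes)(PCy3)Cl2Ru=CHPh (5 mol %), CH2Cl2, 40 °C
Reagents that add atoms: none
Why: Ring-closing metathesis between the monosubstituted and the 1,1-disubstituted olefin closes six-membered ring B with loss of ethene; the trisubstituted ring-A olefin and the electron-poor methylene lactone are poor partners, and the cis-disposed chains give the cis-fused bicycle.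

Step 13
Reactants: 19 cis-fused ring-fusion diol
Product: 20 ten-membered 3,8-dione (4Z and ring-cis C1=C10 olefins, C14 silyl ether, cis-fused methylene lactone)
Conditions: Pb(OAc)4 (1.1 equiv), CH2Cl2, −20 °C, 10 min; cold aq. NaHCO3; used at once
Reagents that add atoms: none
Why: Criegee glycol cleavage: the two cis ring-fusion hydroxyls exchange acetate on tetravalent lead to give a five-membered cyclic plumbate, which fragments in a concerted two-electron step to the C3 and C8 ketones and lead diacetate. The closest known reaction type is the cleavage of cis-decalin-9,10-diols to cyclodecane-1,6-diones. The ten-membered ring is not closed by bond formation but unveiled by scission of the zero-atom bridge of the bicyclo[4.4.0] skeleton, so no cyclisation entropy or transannular strain is met in a bond-forming transition state. No stereocentre is created; the two carbinol centres are erased and C6 and C7 are not involved. Both olefins emerge ring-cis because each was part of a cyclohexene. The step needs chemoselectivity for the glycol over three olefins and an allylic silyl ether, secured by the oxidant's need for a 1,2-diol chelate, and it needs the cis diol, which steps 6 and 11 provide. The product is a 1,6-dione with an acidic C7–H beside a β-acyloxy ketone, so the reaction is run cold, worked up at neutral pH and followed immediately by reduction.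

Step 14
Reactants: 20 ten-membered 3,8-dione
Product: 21 (8R)-8-hydroxy 3-enone (O8 cis to C11, as in the target)
Conditions: Zn(BH4)2, Et2O/DME, −20 °C; aq. NH4Cl
Reagents that add atoms: none
Why: Zn(BH4)2 reduces saturated ketones in the presence of conjugated enones and is neutral, so the C3 enone, the methylene lactone and C7 are left alone. Hydride is expected to approach C8 from the ring periphery, anti to the C6–C7 bond (Felkin–Anh arrangement with H7 inside), giving the 8R carbinol; this is to be confirmed before acylation.

Step 15
Reactants: 21 (8R)-8-hydroxy 3-enone; 22 (R)-2-methylbutanoic acid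
Product: 23 8-O-[(2R)-2-methylbutanoyl] 3-enone
Conditions: 22, EDC·HCl, 4-(dimethylamino)pyridine (cat.), CH2Cl2, 0 to 25 °C
Reagents that add atoms: none
Why: Steglich esterification with retention at C8; catalytic base at low temperature limits epimerisation of the acid's α-centre, and prompt acylation removes the free O8 that could translactonise.

Step 16
Reactants: 23 8-ester 3-enone
Product: 24 (3S)-allylic alcohol (8-ester, C14 silyl ether)
Conditions: (R)-2-methyl-CBS-oxazaborolidine [(3aR)-1-methyl-3,3-diphenyltetrahydro-1H,3H-pyrrolo[1,2-c][1,3,2]oxazaborole] (20 mol %), catecholborane, toluene, −78 °C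
Reagents that add atoms: none
Why: Corey–Bakshi–Shibata reduction: the (R)-catalyst binds the carbonyl anti to the larger α-methylvinyl side and delivers hydride to give the 3S alcohol under reagent control. Catecholborane at −78 °C gives only 1,2-reduction and does not touch the esters, the lactone or the olefins.

Step 17
Reactants: 24 (3S)-allylic alcohol with C14 silyl ether
Product: 25 3,14-diol (8-ester, ring-cis C1=C10 olefin)
Conditions: HF·pyridine, pyridine, THF, 0 °C
Reagents that add atoms: none
Why: Fluoride cleavage of the primary allylic silyl ether under buffered conditions in which the esters, the lactone and the allylic alcohols are stable.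

Step 18
Reactants: 25 3,14-diol
Product: 26 CNP0356520.2, (1R,3S,6S,7R,8R,10R)-1,10-epoxy-3,14-dihydroxy-8-[(2R)-2-methylbutanoyloxy]germacra-4Z,11(13)-dien-12,6-olide
Conditions: Ti(OiPr)4, D-(−)-diethyl tartrate, t-BuOOH, 4 Å molecular sieves, CH2Cl2, −20 °C
Reagents that add atoms: tert-butyl hydroperoxide, CC(C)(C)OO
Why: Sharpless asymmetric epoxidation: the primary allylic alcohol with 2,3-(E) substitution is the fast-reacting substrate type. D-(−)-diethyl tartrate, the enantiomer that turns (E)-hex-2-en-1-ol into the (2R,3R)-epoxy alcohol, delivers oxygen to the face that gives 1R,10R. The secondary C3 alcohol flanks a Z-substituted ring olefin, a slow substrate class, so C4=C5 and the methylene lactone remain.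

## Compound list

1 | (S)-carvone, (5S)-2-methyl-5-(prop-1-en-2-yl)cyclohex-2-en-1-one | CC1=CC[C@@H](CC1=O)C(C)=C | starting material
2 | (5S)-5-(3-chloroprop-1-en-2-yl)-2-methylcyclohex-2-en-1-one | CC1=CC[C@@H](CC1=O)C(=C)CCl | intermediate
3 | 2-[(1S)-4-methyl-5-oxocyclohex-3-en-1-yl]prop-2-enal | CC1=CC[C@@H](CC1=O)C(=C)C=O | intermediate
4 | 2-[(1S)-4-methyl-5-oxocyclohex-3-en-1-yl]prop-2-enoic acid | CC1=CC[C@@H](CC1=O)C(=C)C(=O)O | intermediate
5 | 2-[(1S,2R)-2-bromo-4-methyl-5-oxocyclohex-3-en-1-yl]prop-2-enoic acid (bromine on C6, trans to the side chain) | Br[C@@H]1C=C(C)C(=O)C[C@H]1C(=C)C(O)=O | intermediate (not isolated)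
6 | (3aS,7aS)-6-methyl-3-methylidene-3,3a,4,7a-tetrahydro-1-benzofuran-2,5-dione (cis-fused lactone enone) | C=C1C(=O)O[C@H]2C=C(C)C(=O)C[C@@H]12 | intermediate
7 | triethylsilyl dienol ether of 6 (C3–OSiEt3, C3=C8, C4=C5) | C=C1C(=O)O[C@H]2C=C(C)C(O[Si](CC)(CC)CC)=C[C@@H]12 | intermediate (not isolated)
8 | (3aS,4R,7aS)-6-methyl-3-methylidene-4-[(triethylsilyl)oxy]-3,3a,4,7a-tetrahydro-1-benzofuran-2,5-dione (8α-OSiEt3) | C=C1C(=O)O[C@H]2C=C(C)C(=O)[C@H](O[Si](CC)(CC)CC)[C@@H]12 | intermediate
9 | allyl bromide | C=CCBr | starting material
10 | 3α-allyl-3β-hydroxy-8α-triethylsilyloxy adduct of 8 | C=C1C(=O)O[C@H]2C=C(C)[C@](O)(CC=C)[C@H](O[Si](CC)(CC)CC)[C@@H]12 | intermediate (not isolated)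
11 | 3α-allyl-3β,8α-diol (cis-fused lactone, C4=C5) | C=C1C(=O)O[C@H]2C=C(C)[C@](O)(CC=C)[C@H](O)[C@@H]12 | intermediate
12 | 3α-allyl-3β-hydroxy 8-ketone | C=C1C(=O)O[C@H]2C=C(C)[C@](O)(CC=C)C(=O)[C@@H]12 | intermediate
13 | 3α-allyl-3β-trimethylsilyloxy 8-ketone | C=C1C(=O)O[C@H]2C=C(C)[C@](O[Si](C)(C)C)(CC=C)C(=O)[C@@H]12 | intermediate
14 | 2-methylidenepropane-1,3-diol | C=C(CO)CO | starting material
15 | 2-({[tert-butyl(dimethyl)silyl]oxy}methyl)prop-2-en-1-ol | C=C(CO)CO[Si](C)(C)C(C)(C)C | intermediate
16 | {[2-(bromomethyl)prop-2-en-1-yl]oxy}(tert-butyl)dimethylsilane | C=C(CBr)CO[Si](C)(C)C(C)(C)C | intermediate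
17 | 3β-trimethylsilyloxy-8β-hydroxy bis-allyl adduct (both chains α) | C=C1C(=O)O[C@H]2C=C(C)[C@](O[Si](C)(C)C)(CC=C)[C@](O)(CC(=C)CO[Si](C)(C)C(C)(C)C)[C@@H]12 | intermediate (not isolated)
18 | 3α-allyl-8α-[2-(silyloxymethyl)allyl]-3β,8β-diol (cis diol) | C=C1C(=O)O[C@H]2C=C(C)[C@](O)(CC=C)[C@](O)(CC(=C)CO[Si](C)(C)C(C)(C)C)[C@@H]12 | intermediate
19 | cis-fused hexahydronaphthalene ring-fusion 3β,8β-diol with fused methylene lactone (key-step precursor) | C=C1C(=O)O[C@H]2C=C(C)[C@]3(O)CC=C(CO[Si](C)(C)C(C)(C)C)C[C@]3(O)[C@@H]12 | intermediate
20 | ten-membered 3,8-dione, 14-O-silyl-3,8-dioxogermacra-1(10),4Z,11(13)-trien-12,6-olide with ring-cis C1=C10 (key-step product) | C=C1C(=O)O[C@H]2/C=C(/C)C(=O)C/C=C(CO[Si](C)(C)C(C)(C)C)\CC(=O)[C@@H]12 | intermediate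
21 | (8R)-8-hydroxy 3-enone | C=C1C(=O)O[C@H]2/C=C(/C)C(=O)C/C=C(CO[Si](C)(C)C(C)(C)C)\C[C@@H](O)[C@@H]12 | intermediate
22 | (R)-2-methylbutanoic acid | OC(=O)[C@H](C)CC | starting material
23 | 8-O-[(2R)-2-methylbutanoyl] 3-enone | C=C1C(=O)O[C@H]2/C=C(/C)C(=O)C/C=C(CO[Si](C)(C)C(C)(C)C)\C[C@@H](OC(=O)[C@H](C)CC)[C@@H]12 | intermediate
24 | (3S)-3-hydroxy 8-ester with C14 silyl ether | C=C1C(=O)O[C@H]2/C=C(/C)[C@@H](O)C/C=C(CO[Si](C)(C)C(C)(C)C)\C[C@@H](OC(=O)[C@H](C)CC)[C@@H]12 | intermediate
25 | (3S)-3,14-dihydroxy 8-ester, ring-cis C1=C10 olefin | C=C1C(=O)O[C@H]2/C=C(/C)[C@@H](O)C/C=C(CO)\C[C@@H](OC(=O)[C@H](C)CC)[C@@H]12 | intermediate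
26 | CNP0356520.2, (1R,3S,6S,7R,8R,10R)-1,10-epoxy-3,14-dihydroxy-8-[(2R)-2-methylbutanoyloxy]germacra-4Z,11(13)-dien-12,6-olide | C=C1C(=O)O[C@H]2/C=C(/C)[C@@H](O)C[C@H]3O[C@@]3(CO)C[C@@H](OC(=O)[C@H](C)CC)[C@@H]12 | target

## Step count and least certain steps

Total: 18 steps. Longest linear sequence: 16 steps (steps 1–8 and 11–18 from (S)-carvone); steps 9 and 10 make the C4 fragment.

**Step 13 (key step).** The cleavage itself is reliable. The likely failure is decay of dione 20 during work-up and handling: transannular aldol closure between the 1,6-related ketones, or enolisation at C7 followed by epimerisation, olefin migration or E1cB opening of the lactone. Fallback, from 19: cleave with NaIO4 on wet silica in CH2Cl2 (no acid, no lead salts) and, in the same flask, reduce both ketones of the transient dione with NaBH4/CeCl3·7H2O in MeOH at −78 °C to the 3,8-diol F1. MnO2 then reoxidises only the allylic C3 carbinol. The route is rejoined at 21. This replaces isolation of 20 and the selective mono-reduction by a global reduction and a selective allylic oxidation.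

**Step 4.** Hydrogen abstraction may be unselective: the allylic C7–H next to the acrylate competes with C6–H, and a C7 or cis-C6 bromide would lose HBr and aromatise. Fallback, from 4: thermodynamic silylation (Me3SiCl, NaI, Et3N, MeCN) gives the linear bis-silylated dienol ether F2. Dimethyldioxirane oxidises C6 anti to the side chain, and work-up gives the trans-6-hydroxy acid F3. Intramolecular Mitsunobu reaction (PPh3, DIAD) closes the lactone with inversion. The route is rejoined at 6.

**Step 11 (with step 6).** Facial selectivity in the two carbonyl additions is the main stereochemical uncertainty before the key step. If either chain enters from the β face, the hydroxyls end up trans and a cyclic plumbate cannot form.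

**Step 14.** Hydride may add to the wrong face of the C8 ketone, since medium-ring conformation or zinc chelation to O6 can override the Felkin preference, and some enone reduction is possible. A free 8β-hydroxyl may also translactonise. Fallback, from 20: if the same reduction gives the 8S alcohol F4 (O8 trans to C11, unable to translactonise), esterify it with 22 under Mitsunobu conditions (PPh3, DIAD, toluene), which inverts C8. The route is rejoined at 23.

**Step 18.** The free C3 hydroxyl may bind titanium and erode the rate or the facial control of the epoxidation, and the substrate's own bias may oppose the tartrate. Fallback, from 24: silylate O3 (t-BuMe2SiOTf, 2,6-lutidine) to the bis-silyl ether F5. Remove the primary allylic silyl group selectively (HF·pyridine, pyridine, 0 °C) to give the mono-alcohol F6. Epoxidise this single-hydroxyl substrate with Ti(OiPr)4, D-(−)-diethyl tartrate and t-BuOOH to give F7, then desilylate with HF·pyridine at 25 °C. The route is rejoined at 26.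

Further compounds
F1 | step 13 | (3RS,8R)-3,8-dihydroxy-14-O-silyl germacra-1(10),4Z,11(13)-trien-12,6-olide (C3 unassigned, reoxidised later) | C=C1C(=O)O[C@H]2/C=C(/C)C(O)C/C=C(CO[Si](C)(C)C(C)(C)C)\C[C@@H](O)[C@@H]12
F2 | step 4 | trimethylsilyl 2-[(1R)-4-methyl-5-(trimethylsilyloxy)cyclohexa-2,4-dien-1-yl]prop-2-enoate (linear dienol ether) | CC1=C(O[Si](C)(C)C)C[C@H](C=C1)C(=C)C(=O)O[Si](C)(C)C
F3 | step 4 | 2-[(1S,2R)-2-hydroxy-4-methyl-5-oxocyclohex-3-en-1-yl]prop-2-enoic acid (hydroxyl trans to the side chain) | O[C@@H]1C=C(C)C(=O)C[C@H]1C(=C)C(O)=O
F4 | step 14 | (8S)-8-hydroxy 3-enone (C8 epimer of 21) | C=C1C(=O)O[C@H]2/C=C(/C)C(=O)C/C=C(CO[Si](C)(C)C(C)(C)C)\C[C@H](O)[C@@H]12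
F5 | step 18 | 3,14-bis-O-[tert-butyl(dimethyl)silyl] derivative of 25 | C=C1C(=O)O[C@H]2/C=C(/C)[C@@H](O[Si](C)(C)C(C)(C)C)C/C=C(CO[Si](C)(C)C(C)(C)C)\C[C@@H](OC(=O)[C@H](C)CC)[C@@H]12
F6 | step 18 | 3-O-[tert-butyl(dimethyl)silyl] derivative of 25 (free C14 alcohol) | C=C1C(=O)O[C@H]2/C=C(/C)[C@@H](O[Si](C)(C)C(C)(C)C)C/C=C(CO)\C[C@@H](OC(=O)[C@H](C)CC)[C@@H]12
F7 | step 18 | 3-O-[tert-butyl(dimethyl)silyl] derivative of 26 | C=C1C(=O)O[C@H]2/C=C(/C)[C@@H](O[Si](C)(C)C(C)(C)C)C[C@H]3O[C@@]3(CO)C[C@@H](OC(=O)[C@H](C)CC)[C@@H]12
A1 | alternative 1 | O3,O6-diisopropylsilylene-bridged ten-membered carbocycle with methyl acrylate side chain | CC(C)[Si]1(C(C)C)O[C@H]2/C=C(/C)[C@@H](O1)C[C@H]3O[C@@]3(CO[Si](C)(C)C(C)(C)C)C[C@@H](OC(=O)[C@H](C)CC)[C@H]2C(=C)C(=O)OC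
A2 | alternative 2 | isoxazoline-bridged ten-membered carbocycle with 10,14-epoxide and O8 4-methoxybenzyl ether | C1C(=O)O[C@H]2/C=C(/C)C3=NO[C@H](C3)[C@@]4(CO4)C[C@@H](OCc5ccc(OC)cc5)[C@@H]12
A3 | alternative 3 | cyclodec-5-ynone with O3 tert-butyldimethylsilyl, O6 triethylsilyl and O8 4-methoxybenzyl ethers and a CH2CO2Me chain on C7 | O=C1CC[C@H](O[Si](C)(C)C(C)(C)C)C#C[C@H](O[Si](CC)(CC)CC)[C@H](CC(=O)OC)[C@H](OCc2ccc(OC)cc2)C1
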